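**Plan**

Locants used: seven-membered ring C1 (carbinol), C5 (O-angeloyl), C6 (lactone O), C7, C8, C9, C10 (methyl C14); lactone C11 (methyl C13) and C12 (C=O); side chain C2 (C=O), C3, C4 (OH), C15.
Retrosynthesis: the angelate ester and the C2 ketone (masked as a C2≡C3 alkyne) come off first; the lactone is then cut at O–C6 and at C12–C11, which excises CO2 and leaves a C5–C6 epoxide and a C11 alkenyl triflate; C1–C2 is cut to a cycloheptenone and an alkynyl anion; the cycloheptenone is contracted to a chiral-pool cyclohexanone.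
Enabling feature: on the cycloheptane the lactone oxygen at C6 is cis to C11 (cis-fused five-membered lactone ring) but trans to the oxygen at C5. This is the pattern left when a carboxylate on C11 opens a C5–C6 epoxide at C6 from the rear, so the O–C12(=O) unit can enter as CO2 between a nucleophilic C11 and an electrophilic C6 that flank C7.
Forward: cyclohexane (from limonene oxide), then the seven-membered ring by one-carbon ring expansion, then the C1 side chain, the epoxide, the lactone ring (CO2), C11 reduction, angelate, alkyne hydration and desilylation.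
Stereochemistry: C7 and C4 from the chiral pool; C10 by a stereospecific hydride shift; C1 and the C5–C6 epoxide by attack on the ring face opposite the cis C7/C10 substituents; C6 by inversion in the key step; C11 by convex-face protonation of the cis-fused lactone enolate.

Key step: step 11

Assumption: (+)-trans-limonene 1,2-oxide is taken as available as the single diastereomer; the cyclopropane configuration drawn for 4, 5 and 6 (addition anti to both ring substituents) is of no consequence because both centres are erased in step 6.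

**Route**

Step 1
Reactants: 1 (+)-trans-limonene 1,2-oxide
Product: 2 cis-dihydrocarvone
Conditions: ZnBr2 (10 mol%), toluene, 60 °C
Reagents that add atoms: none
Why: Meinwald rearrangement: ZnBr2 ionises the tertiary C–O bond and the neighbouring hydride shifts suprafacially to the face opposite the departing oxygen, so the methyl group of the trans-epoxide should end cis to the isopropenyl group (C10 set; C7 comes from the starting material).

Step 2
Reactants: 2 cis-dihydrocarvone
Product: 3 kinetic trimethylsilyl enol ether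
Conditions: LiN(i-Pr)2, THF, −78 °C; Me3SiCl, −78 °C to rt
Reagents that add atoms: chlorotrimethylsilane, C[Si](C)(C)Cl
Why: Kinetic enolate formation and O-silylation: the amide base removes a proton from the CH2 group and not from the methine, so the methyl-bearing stereocentre is not touched.

Step 3
Reactants: 3 kinetic trimethylsilyl enol ether
Product: 4 siloxycyclopropane
Conditions: Et2Zn, CH2I2, toluene, 0 °C to rt
Reagents that add atoms: diiodomethane, ICI
Why: Simmons–Smith cyclopropanation (Et2Zn/CH2I2 variant): the electron-rich silyl enol ether should react in preference to the 1,1-disubstituted alkene, and the two new ring-fusion centres are erased again in step 6.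

Step 4
Reactants: 4 siloxycyclopropane
Product: 5 methyl ketone
Conditions: O3, CH2Cl2, −78 °C; then Me2S, −78 °C to rt
Reagents that add atoms: ozone, [O-][O+]=O
Why: Ozonolysis with reductive work-up cleaves the only alkene to the methyl ketone without creating a stereocentre.

Step 5
Reactants: 5 methyl ketone
Product: 6 alkenyl triflate
Conditions: KN(SiMe3)2, THF, −78 °C; PhNTf2, −78 to 0 °C
Reagents that add atoms: N-phenylbis(trifluoromethanesulfonimide), O=S(=O)(N(c1ccccc1)S(=O)(=O)C(F)(F)F)C(F)(F)F
Why: Kinetic enolisation and O-triflation: the hindered base should deprotonate the methyl group in preference to the ring methine, and the only ketone present is trapped as the 1,1-disubstituted alkenyl triflate.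

Step 6
Reactants: 6 alkenyl triflate
Product: 8 cycloheptenone, via β-chloro ketone 7 (not isolated)
Conditions: FeCl3, DMF, 0 °C; then NaOAc, MeOH, 40 °C
Reagents that add atoms: none
Why: Ito–Saegusa ring expansion: single-electron oxidation of the siloxycyclopropane by FeCl3 cleaves the ring-fusion bond, chlorine transfer gives the β-chloro ketone and E1cB loss of HCl gives the enone; no stereocentre is formed and the weak base is chosen to leave the α'-methine untouched.

Step 7
Reactants: 9 (R)-but-3-yn-2-ol
Product: 10 silyl ether of the alkynol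
Conditions: t-BuMe2SiCl, imidazole, CH2Cl2, rt
Reagents that add atoms: tert-butyldimethylsilyl chloride, CC(C)(C)[Si](C)(C)Cl
Why: Standard silyl ether formation protects the C4 hydroxyl through to the last step; the stereocentre is not involved.

Step 8
Reactants: 8 cycloheptenone; 10 silyl ether of the alkynol
Product: 13 tertiary propargylic alcohol, via lithium acetylide 11 (not isolated), via alkynylcerium dichloride 12 (not isolated)
Conditions: 10, n-BuLi, THF, −78 °C; CeCl3, −78 °C; then 8, −78 °C; aq. NH4Cl
Reagents that add atoms: none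
Why: Organocerium 1,2-addition: the weakly basic alkynylcerium should add to the enone carbonyl without enolising the α'-methine and should attack the face opposite the cis-disposed C10 methyl and C7 alkenyl groups, which places the new hydroxyl cis to the methyl (C1 set).

Step 9
Reactants: 13 tertiary propargylic alcohol
Product: 14 trimethylsilyl ether
Conditions: N-(trimethylsilyl)imidazole, CH2Cl2, rt
Reagents that add atoms: N-(trimethylsilyl)imidazole, C[Si](C)(C)n1ccnc1
Why: Silylation of the tertiary alcohol removes its hydrogen-bond directing effect and makes the oxygen-bearing face the hindered one for step 10.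

Step 10
Reactants: 14 trimethylsilyl ether
Product: 15 epoxide
Conditions: m-CPBA, NaHCO3, CH2Cl2, 0 °C to rt
Reagents that add atoms: m-chloroperoxybenzoic acid, OOC(=O)c1cccc(Cl)c1
Why: Prilezhaev epoxidation: the peracid should react only with the ring alkene (alkenyl triflate and alkyne are electron-poor) and should approach anti to the allylic silyloxy group and the C7 substituent, that is syn to the slim alkynyl group, giving the epoxide trans to the C7 side chain (C5 and C6 set).

Step 11
Reactants: 15 epoxide
Product: 17 α-methylene lactone diol, via epoxy carboxylate 16 (not isolated)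
Conditions: CoI2(2,9-dimethyl-1,10-phenanthroline) (10 mol%), Mn powder, CO2 (1 atm), DMA, rt; then 10% aq. citric acid, MeOH, rt
Reagents that add atoms: carbon dioxide, O=C=O
Why: Reductive carboxylation followed by epoxide-opening lactonisation: Mn reduces the CoI2 complex to monovalent cobalt, which inserts into the alkenyl C–OTf bond, and after a further one-electron reduction the alkenylcobalt adds to CO2, forging C11–C12 and giving the manganese carboxylate 16. On acidification the carboxyl oxygen attacks C6 from the face opposite the oxirane oxygen in a 5-exo-tet closure that forms the γ-lactone ring and the O–C6 bond, while the epoxide C5–O bond stays and becomes the free C5 hydroxyl. The closest known reaction types are the cobalt- or nickel-catalysed reductive carboxylation of alkenyl triflates with CO2 and the acid-promoted lactonisation of γ,δ-epoxy acids. C6 is inverted, which gives the cis ring fusion and the trans C5–O/C6–O relationship; C5 and C7 are untouched and C11 stays trigonal. The step needs chemoselective activation of the C–OTf bond beside the epoxide and the alkyne, which the fast oxidative addition of alkenyl triflates and the hindered alkyne on the opposite ring face should secure, and attack at C6 and not C5, which the five-membered ring size and the neopentyl character of C5 should secure; the dilute acid also removes the labile tertiary trimethylsilyl ether.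

Step 12
Reactants: 17 α-methylene lactone diol
Product: 18 α-methyl lactone diol
Conditions: NaBH4, MeOH, 0 °C; aq. NH4Cl
Reagents that add atoms: none
Why: Conjugate hydride reduction of the α-methylene lactone followed by kinetic protonation of the lactone enolate on the convex face of the cis-fused bicycle should put H-11 syn to H-6/H-7 and the methyl on the concave face as in the target (C11 set).

Step 13
Reactants: 18 α-methyl lactone diol; 19 angelic acid
Product: 21 angelate ester, via mixed anhydride 20 (not isolated)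
Conditions: 19, 2,4,6-trichlorobenzoyl chloride, Et3N, toluene, rt; then 18, toluene, 70 °C
Reagents that add atoms: none
Why: Yamaguchi-type mixed-anhydride esterification run without a nucleophilic catalyst should acylate the secondary C5 hydroxyl (the tertiary one is inert) and keep the Z geometry of the angelate.

Step 14
Reactants: 21 angelate ester
Product: 23 α-hydroxy ketone, via alkylidene carbonate 22 (not isolated)
Conditions: AgOAc (10 mol%), DBU (20 mol%), CO2 (1 atm), MeCN, rt; then H2O, rt
Reagents that add atoms: carbon dioxide, O=C=O; water, O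
Why: Silver-catalysed carboxylative cyclisation of the tertiary propargylic alcohol with CO2 (5-exo-dig attack of the carbonate oxygen on C2) and hydrolysis of the resulting α-alkylidene cyclic carbonate amount to a regioselective alkyne hydration that places the carbonyl at C2, next to the carbinol.

Step 15
Reactants: 23 α-hydroxy ketone
Product: 24 target CNP0321985.1
Conditions: HF·pyridine, pyridine, THF, 0 °C to rt
Reagents that add atoms: none
Why: Fluoride-mediated silyl ether cleavage under buffered, non-basic conditions should free the C4 hydroxyl without retro-aldol or elimination of the β-hydroxy ketone.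

**Compound list**

1 | (+)-trans-limonene 1,2-oxide, (1S,4R,6R)-1-methyl-4-(prop-1-en-2-yl)-7-oxabicyclo[4.1.0]heptane | [C@@H]12C[C@H](C(C)=C)CC[C@]1(C)O2 | starting material
2 | cis-dihydrocarvone, (2S,5R)-2-methyl-5-(prop-1-en-2-yl)cyclohexan-1-one | O=C1C[C@H](C(C)=C)CC[C@@H]1C | intermediate
3 | trimethyl{[(3R,6S)-6-methyl-3-(prop-1-en-2-yl)cyclohex-1-en-1-yl]oxy}silane | C[Si](C)(C)OC1=C[C@H](C(C)=C)CC[C@@H]1C | intermediate
4 | trimethyl{[(1S,2S,5R,6S)-2-methyl-5-(prop-1-en-2-yl)bicyclo[4.1.0]heptan-1-yl]oxy}silane | C[Si](C)(C)O[C@]12C[C@H]1[C@H](C(C)=C)CC[C@@H]2C | intermediate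
5 | 1-[(1S,2R,5S,6S)-5-methyl-6-(trimethylsilyloxy)bicyclo[4.1.0]heptan-2-yl]ethan-1-one | C[Si](C)(C)O[C@]12C[C@H]1[C@H](C(C)=O)CC[C@@H]2C | intermediate
6 | 1-[(1S,2R,5S,6S)-5-methyl-6-(trimethylsilyloxy)bicyclo[4.1.0]heptan-2-yl]ethenyl trifluoromethanesulfonate | C[Si](C)(C)O[C@]12C[C@H]1[C@H](C(=C)OS(=O)(=O)C(F)(F)F)CC[C@@H]2C | intermediate
7 | (3R,4S,7S)-3-chloro-7-methyl-4-[1-(trifluoromethylsulfonyloxy)ethenyl]cycloheptan-1-one (chloride configuration of no consequence) | O=C1C[C@@H](Cl)[C@H](C(=C)OS(=O)(=O)C(F)(F)F)CC[C@@H]1C | intermediate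
8 | (4R,7S)-7-methyl-4-[1-(trifluoromethylsulfonyloxy)ethenyl]cyclohept-2-en-1-one | O=C1C=C[C@H](C(=C)OS(=O)(=O)C(F)(F)F)CC[C@@H]1C | intermediate
9 | (R)-but-3-yn-2-ol | C#C[C@@H](C)O | starting material
10 | (R)-tert-butyl(but-3-yn-2-yloxy)dimethylsilane | C#C[C@@H](C)O[Si](C)(C)C(C)(C)C | intermediate
11 | lithium acetylide of 10 | [Li]C#C[C@@H](C)O[Si](C)(C)C(C)(C)C | intermediate
12 | dichloro{(3R)-3-[(tert-butyldimethylsilyl)oxy]but-1-yn-1-yl}cerium | Cl[Ce](Cl)C#C[C@@H](C)O[Si](C)(C)C(C)(C)C | intermediate
13 | 1-[(1R,4S,5S)-4-{(3R)-3-[(tert-butyldimethylsilyl)oxy]but-1-yn-1-yl}-4-hydroxy-5-methylcyclohept-2-en-1-yl]ethenyl trifluoromethanesulfonate | C1=C[C@H](C(=C)OS(=O)(=O)C(F)(F)F)CC[C@H](C)[C@@]1(O)C#C[C@@H](C)O[Si](C)(C)C(C)(C)C | intermediate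
14 | 1-[(1R,4S,5S)-4-{(3R)-3-[(tert-butyldimethylsilyl)oxy]but-1-yn-1-yl}-5-methyl-4-[(trimethylsilyl)oxy]cyclohept-2-en-1-yl]ethenyl trifluoromethanesulfonate | C1=C[C@H](C(=C)OS(=O)(=O)C(F)(F)F)CC[C@H](C)[C@@]1(O[Si](C)(C)C)C#C[C@@H](C)O[Si](C)(C)C(C)(C)C | intermediate
15 | 1-[(1S,2R,3S,6R,7S)-2-{(3R)-3-[(tert-butyldimethylsilyl)oxy]but-1-yn-1-yl}-3-methyl-2-[(trimethylsilyl)oxy]-8-oxabicyclo[5.1.0]octan-6-yl]ethenyl trifluoromethanesulfonate (epoxide trans to the C7 side chain) | [C@H]12O[C@H]1[C@H](C(=C)OS(=O)(=O)C(F)(F)F)CC[C@H](C)[C@@]2(O[Si](C)(C)C)C#C[C@@H](C)O[Si](C)(C)C(C)(C)C | intermediate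
16 | 2-[(1S,2R,3S,6S,7S)-2-{(3R)-3-[(tert-butyldimethylsilyl)oxy]but-1-yn-1-yl}-3-methyl-2-[(trimethylsilyl)oxy]-8-oxabicyclo[5.1.0]octan-6-yl]prop-2-enoic acid (formed as its manganese carboxylate) | [C@H]12O[C@H]1[C@H](C(=C)C(=O)O)CC[C@H](C)[C@@]2(O[Si](C)(C)C)C#C[C@@H](C)O[Si](C)(C)C(C)(C)C | intermediate
17 | (3aS,6S,7R,8S,8aR)-7-{(3R)-3-[(tert-butyldimethylsilyl)oxy]but-1-yn-1-yl}-7,8-dihydroxy-6-methyl-3-methylideneoctahydro-2H-cyclohepta[b]furan-2-one | O[C@H]1[C@@H]2OC(=O)C(=C)[C@@H]2CC[C@H](C)[C@@]1(O)C#C[C@@H](C)O[Si](C)(C)C(C)(C)C | intermediate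
18 | (3R,3aS,6S,7R,8S,8aR)-7-{(3R)-3-[(tert-butyldimethylsilyl)oxy]but-1-yn-1-yl}-7,8-dihydroxy-3,6-dimethyloctahydro-2H-cyclohepta[b]furan-2-one | O[C@H]1[C@@H]2OC(=O)[C@H](C)[C@@H]2CC[C@H](C)[C@@]1(O)C#C[C@@H](C)O[Si](C)(C)C(C)(C)C | intermediate
19 | angelic acid, (2Z)-2-methylbut-2-enoic acid | C/C=C(/C)C(=O)O | starting material
20 | (2Z)-2-methylbut-2-enoic 2,4,6-trichlorobenzoic anhydride | C/C=C(/C)C(=O)OC(=O)c1c(Cl)cc(Cl)cc1Cl | intermediate
21 | (3R,3aS,6S,7R,8S,8aR)-7-{(3R)-3-[(tert-butyldimethylsilyl)oxy]but-1-yn-1-yl}-7-hydroxy-3,6-dimethyl-2-oxooctahydro-2H-cyclohepta[b]furan-8-yl (2Z)-2-methylbut-2-enoate | C/C=C(/C)C(=O)O[C@H]1[C@@H]2OC(=O)[C@H](C)[C@@H]2CC[C@H](C)[C@@]1(O)C#C[C@@H](C)O[Si](C)(C)C(C)(C)C | intermediate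
22 | spiro (Z)-4-alkylidene-1,3-dioxolan-2-one formed from the C1 hydroxyl, CO2 and C2 of the alkyne of 21 | C/C=C(/C)C(=O)O[C@H]1[C@@H]2OC(=O)[C@H](C)[C@@H]2CC[C@H](C)[C@]13OC(=O)O/C3=C\[C@@H](C)O[Si](C)(C)C(C)(C)C | intermediate
23 | (3R,3aS,6S,7S,8S,8aR)-7-{(3R)-3-[(tert-butyldimethylsilyl)oxy]butanoyl}-7-hydroxy-3,6-dimethyl-2-oxooctahydro-2H-cyclohepta[b]furan-8-yl (2Z)-2-methylbut-2-enoate | C/C=C(/C)C(=O)O[C@H]1[C@@H]2OC(=O)[C@H](C)[C@@H]2CC[C@H](C)[C@@]1(O)C(=O)C[C@@H](C)O[Si](C)(C)C(C)(C)C | intermediate
24 | CNP0321985.1, (3R,3aS,6S,7S,8S,8aR)-7-hydroxy-7-[(3R)-3-hydroxybutanoyl]-3,6-dimethyl-2-oxooctahydro-2H-cyclohepta[b]furan-8-yl (2Z)-2-methylbut-2-enoate | C/C=C(/C)C(=O)O[C@H]1[C@@H]2OC(=O)[C@H](C)[C@@H]2CC[C@H](C)[C@@]1(O)C(=O)C[C@@H](C)O | target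

**Count and risks**

Total steps: 15. Longest linear sequence: 14 steps (steps 1 to 6 and 8 to 15, from 1 to 24); step 7 is a one-step side branch.

Most likely to fail, step 11: the low-valent metals may reduce or open the oxirane, or the alkenylmetal may be protonated before it captures CO2. Fallback: from 15, palladium-catalysed methoxycarbonylation (Pd(OAc)2, 1,3-bis(diphenylphosphino)propane, CO 1 atm, MeOH, Et3N, DMF, 60 °C) would give the methyl acrylate F1. Saponification with LiOH in aqueous THF would give the carboxylate of 16, where the fallback comes back to the route; acidification as in step 11 then leads to 17. In this variant C12 comes from CO and the ring oxygen from hydroxide, so no reducing metal meets the epoxide.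

Second, step 10: facial selectivity may be poor, or the trimethylsilyl group may be lost so that the free hydroxyl directs the oxygen to the wrong face. Fallback: from 14, dihydroxylation with OsO4 (cat.) and N-methylmorpholine N-oxide in acetone/H2O, expected to occur anti to the allylic silyloxy group, would give the cis-5,6-diol F2. SO2Cl2 and Et3N (CH2Cl2, −78 °C) would close the cyclic sulfate F3. Under the conditions of step 11 the carboxylate would open the cyclic sulfate at C6 with inversion to the lactone hydrogen sulfate F4. Dilute H2SO4 in wet THF would then hydrolyse the sulfate ester and the trimethylsilyl ether to 17, where the route is rejoined.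

Third, step 13: acylation of the hindered C5 hydroxyl may be slow, and during prolonged heating the activated angelate may isomerise from Z to E. Fallback: from 18, esterification with 2-[bis(2,2,2-trifluoroethoxy)phosphoryl]propanoic acid (DCC, DMAP, CH2Cl2) would give the phosphonate ester F5. A Still–Gennari olefination with acetaldehyde (KN(SiMe3)2, 18-crown-6, THF, −78 °C) would then build the Z double bond on the ester and come back to the route at 21.

**Further compounds**

F1 | step 11 | methyl 2-[(1S,2R,3S,6S,7S)-2-{(3R)-3-[(tert-butyldimethylsilyl)oxy]but-1-yn-1-yl}-3-methyl-2-[(trimethylsilyl)oxy]-8-oxabicyclo[5.1.0]octan-6-yl]prop-2-enoate | [C@H]12O[C@H]1[C@H](C(=C)C(=O)OC)CC[C@H](C)[C@@]2(O[Si](C)(C)C)C#C[C@@H](C)O[Si](C)(C)C(C)(C)C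
F2 | step 10 | 1-[(1R,2S,3S,4R,5S)-4-{(3R)-3-[(tert-butyldimethylsilyl)oxy]but-1-yn-1-yl}-2,3-dihydroxy-5-methyl-4-[(trimethylsilyl)oxy]cycloheptyl]ethenyl trifluoromethanesulfonate | O[C@H]1[C@@H](O)[C@H](C(=C)OS(=O)(=O)C(F)(F)F)CC[C@H](C)[C@@]1(O[Si](C)(C)C)C#C[C@@H](C)O[Si](C)(C)C(C)(C)C
F3 | step 10 | 5,6-cyclic sulfate of F2 (sulfate on the face opposite the C7 side chain) | [C@H]12OS(=O)(=O)O[C@H]1[C@H](C(=C)OS(=O)(=O)C(F)(F)F)CC[C@H](C)[C@@]2(O[Si](C)(C)C)C#C[C@@H](C)O[Si](C)(C)C(C)(C)C
F4 | step 10 | (3aS,6S,7R,8S,8aR)-7-{(3R)-3-[(tert-butyldimethylsilyl)oxy]but-1-yn-1-yl}-6-methyl-3-methylidene-2-oxo-7-[(trimethylsilyl)oxy]octahydro-2H-cyclohepta[b]furan-8-yl hydrogen sulfate | OS(=O)(=O)O[C@H]1[C@@H]2OC(=O)C(=C)[C@@H]2CC[C@H](C)[C@@]1(O[Si](C)(C)C)C#C[C@@H](C)O[Si](C)(C)C(C)(C)C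
F5 | step 13 | 2-[bis(2,2,2-trifluoroethoxy)phosphoryl]propanoate ester of the C5 hydroxyl of 18 (epimeric at the phosphonate carbon) | CC(P(=O)(OCC(F)(F)F)OCC(F)(F)F)C(=O)O[C@H]1[C@@H]2OC(=O)[C@H](C)[C@@H]2CC[C@H](C)[C@@]1(O)C#C[C@@H](C)O[Si](C)(C)C(C)(C)C
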